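**Assumption (one line):** the (2R,5R)-thiolane is taken to give the (2S,3S)-oxirane by analogy with its benzyl ylide (if the sense is opposite, the (2S,5S)-sulfide is used); "prenyl" = 3-methylbut-2-en-1-yl.

## Retrosynthetic overview

1. Target 20 ⇐ silyl ether 19 ⇐ hemiketal 18, where the endo aryl group is set last by hydride delivery to the exo face; 18 ⇐ lactone 16 + aryllithium 17.
2. Lactone 16 ⇐ dihydrofuran ester 12 by conjugate hydroxymethylation anti to the aryl group, then lactonisation.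
3. Ester 12 ⇐ vinyl oxirane 11 by an oxirane → 2,5-dihydrofuran ring expansion that carries the ArCH–O stereocentre over untouched.
4. Oxirane 11 ⇐ aldehyde 7 + methyl 2-(bromomethyl)acrylate 9 through a chiral sulfonium ylide.
5. Both aryl units ⇐ catechol 1 via bromophenol 3. Ring order: oxirane → dihydrofuran (exo-aryl ring) → γ-lactone → second tetrahydrofuran ring (aryl addition and reduction at the lactone carbon).

## Route

Step 1
Reactants: 1 catechol
Product: 2 2-methoxyphenol
Conditions: MeI (0.9 equiv), K2CO3, acetone, reflux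
Reagents that add atoms: iodomethane, CI
Why: Williamson mono-O-methylation; sub-stoichiometric MeI and recovery of excess catechol limit dimethylation.

Step 2
Reactants: 2 2-methoxyphenol
Product: 3 4-bromo-2-methoxyphenol
Conditions: NBS, MeCN, 0 °C
Reagents that add atoms: N-bromosuccinimide, BrN1C(=O)CCC1=O
Why: Electrophilic aromatic bromination; the free OH is the stronger donor and directs para to itself.

Step 3
Reactants: 3 4-bromo-2-methoxyphenol; 4 prenyl bromide
Product: 5 4-bromo-2-methoxy-1-prenyloxybenzene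
Conditions: K2CO3, DMF, rt
Reagents that add atoms: none
Why: Williamson ether synthesis of the phenoxide with a primary allylic bromide.

Step 4
Reactants: 5 4-bromo-2-methoxy-1-prenyloxybenzene
Product: 7 3-methoxy-4-prenyloxybenzaldehyde, via aryllithium 6 (not isolated)
Conditions: n-BuLi, THF, −78 °C; DMF; H2O
Reagents that add atoms: n-butyllithium (Li of 6), CCCC[Li]; N,N-dimethylformamide, CN(C)C=O
Why: Bromine–lithium exchange followed by Bouveault formylation; the aryl prenyl ether is inert at −78 °C.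

Step 5
Reactants: 3 4-bromo-2-methoxyphenol
Product: 8 (4-bromo-2-methoxyphenoxy)(tert-butyl)dimethylsilane
Conditions: NaH, THF, 0 °C; TBSCl
Reagents that add atoms: tert-butyldimethylsilyl chloride, CC(C)(C)[Si](C)(C)Cl
Why: O-silylation of the sodium phenoxide gives a group that survives aryllithium formation and is removed by fluoride at the end.

Step 6
Reactants: 7 3-methoxy-4-prenyloxybenzaldehyde; 9 methyl 2-(bromomethyl)prop-2-enoate
Product: 11 methyl 2-[(2S,3S)-3-(3-methoxy-4-prenyloxyphenyl)oxiran-2-yl]prop-2-enoate, via sulfonium bromide 10 (not isolated)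
Conditions: 9, (2R,5R)-2,5-dimethylthiolane (1.2 equiv), MeCN, rt; then 7, Cs2CO3, MeCN/t-BuOH 9:1, 0 °C; trans isomer separated
Reagents that add atoms: (2R,5R)-2,5-dimethylthiolane (kept only in 10), C[C@@H]1CC[C@@H](C)S1
Why: Corey–Chaykovsky epoxidation with a C2-symmetric chiral sulfonium ylide; the sulfide shields one ylide face and reversible betaine formation from the ester-conjugated ylide favours the trans oxirane, setting both oxirane carbons as (2S,3S).

Step 7
Reactants: 11 methyl 2-[(2S,3S)-3-(3-methoxy-4-prenyloxyphenyl)oxiran-2-yl]prop-2-enoate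
Product: 12 methyl (5R)-5-(3-methoxy-4-prenyloxyphenyl)-2,5-dihydrofuran-3-carboxylate
Conditions: 1,4-diazabicyclo[2.2.2]octane (DABCO, 20 mol%), MeCN, 50 °C
Reagents that add atoms: none
Why: Proposed new method: a Lewis-base relay ring expansion in which DABCO adds to the acrylate CH2 (SN2′), the resulting enolate opens the oxirane at the allylic C–O bond, and the alkoxide still attached to the untouched ArCH carbon closes 5-exo-tet on the allylic ammonium carbon with release of DABCO, so the stereocentre is carried over with retention (3S in 11 becomes 5R in 12 by CIP renumbering only) and the acid-labile electron-rich aryl oxirane never meets a Lewis acid; the closest known reactions are the iodide-relay isomerisation of 3,4-epoxybut-1-ene to 2,5-dihydrofuran, the Cu(hfacac)2-catalysed vinyl oxirane ring expansion and amine-catalysed SN2′ substitutions of Morita–Baylis–Hillman derivatives.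

Step 8
Reactants: 12 methyl (5R)-5-(3-methoxy-4-prenyloxyphenyl)-2,5-dihydrofuran-3-carboxylate
Product: 14 methyl (4R,5R)-4-{[dimethyl(propan-2-yloxy)silyl]methyl}-5-(3-methoxy-4-prenyloxyphenyl)oxolane-3-carboxylate, via silyl ketene acetal 13 (not isolated)
Conditions: (i-PrO)Me2SiCH2MgCl, CuBr·SMe2 (20 mol%), TMSCl, THF, −78 to −30 °C; aq. citric acid work-up
Reagents that add atoms: (isopropoxydimethylsilyl)methylmagnesium chloride, CC(C)O[Si](C)(C)C[Mg]Cl; chlorotrimethylsilane (kept only in 13), C[Si](C)(C)Cl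
Why: Copper-catalysed conjugate addition of Tamao's hydroxymethyl anion equivalent; attack anti to the neighbouring C5 aryl group sets C4 (R), and TMSCl traps the enolate so the β-alkoxy ester does not ring-open.

Step 9
Reactants: 14 methyl (4R,5R)-4-{[dimethyl(propan-2-yloxy)silyl]methyl}-5-(3-methoxy-4-prenyloxyphenyl)oxolane-3-carboxylate
Product: 16 (3aS,4R,6aS)-4-(3-methoxy-4-prenyloxyphenyl)tetrahydro-1H,3H-furo[3,4-c]furan-1-one, via hydroxy ester 15 (not isolated)
Conditions: KF, KHCO3, 30% H2O2, THF/MeOH, 45 °C; then DBU (cat.), toluene, 80 °C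
Reagents that add atoms: hydrogen peroxide, OO
Why: Tamao–Fleming oxidation turns C–Si into C–OH with the carbon skeleton intact, then DBU epimerises the ester α-carbon and only the cis isomer can lactonise, which sets C6a (S) and the cis ring fusion.

Step 10
Reactants: 8 (4-bromo-2-methoxyphenoxy)(tert-butyl)dimethylsilane; 16 (3aS,4R,6aS)-4-(3-methoxy-4-prenyloxyphenyl)tetrahydro-1H,3H-furo[3,4-c]furan-1-one
Product: 18 (3aS,4R,6aS)-1-[4-(tert-butyldimethylsilyloxy)-3-methoxyphenyl]-4-(3-methoxy-4-prenyloxyphenyl)tetrahydro-1H,3H-furo[3,4-c]furan-1-ol, via aryllithium 17 (not isolated)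
Conditions: 8, n-BuLi, THF, −78 °C; then 16, −78 °C; H2O
Reagents that add atoms: n-butyllithium (Li of 17), CCCC[Li]
Why: Bromine–lithium exchange and single addition of the aryllithium to the γ-lactone; the tetrahedral lithium alkoxide persists at −78 °C and gives the cyclic hemiketal (anomer mixture, of no consequence).

Step 11
Reactants: 18 (3aS,4R,6aS)-1-[4-(tert-butyldimethylsilyloxy)-3-methoxyphenyl]-4-(3-methoxy-4-prenyloxyphenyl)tetrahydro-1H,3H-furo[3,4-c]furan-1-ol
Product: 19 tert-butyl{2-methoxy-4-[(1S,3aS,4R,6aS)-4-(3-methoxy-4-prenyloxyphenyl)tetrahydro-1H,3H-furo[3,4-c]furan-1-yl]phenoxy}dimethylsilane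
Conditions: Et3SiH, BF3·OEt2, CH2Cl2, −78 °C
Reagents that add atoms: none
Why: Ionic hydrogenation of the hemiketal; the aryl-stabilised oxocarbenium ion of the cis-fused bicycle takes hydride on its convex (exo) face, which leaves the aryl group endo and sets C1 (S).

Step 12
Reactants: 19 tert-butyl{2-methoxy-4-[(1S,3aS,4R,6aS)-4-(3-methoxy-4-prenyloxyphenyl)tetrahydro-1H,3H-furo[3,4-c]furan-1-yl]phenoxy}dimethylsilane
Product: 20 2-methoxy-4-[(1S,3aS,4R,6aS)-4-(3-methoxy-4-prenyloxyphenyl)tetrahydro-1H,3H-furo[3,4-c]furan-1-yl]phenol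
Conditions: TBAF, THF, 0 °C; H2O
Reagents that add atoms: none
Why: Fluoride desilylation of the aryl silyl ether under non-acidic conditions that leave the prenyl ether and the acid-sensitive endo benzylic ether untouched.

## Compound list

1 | catechol (benzene-1,2-diol) | Oc1ccccc1O | starting material
2 | 2-methoxyphenol | COc1ccccc1O | intermediate
3 | 4-bromo-2-methoxyphenol | COc1cc(Br)ccc1O | intermediate
4 | prenyl bromide (1-bromo-3-methylbut-2-ene) | CC(C)=CCBr | starting material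
5 | 4-bromo-2-methoxy-1-prenyloxybenzene | COc1cc(Br)ccc1OCC=C(C)C | intermediate
6 | (3-methoxy-4-prenyloxyphenyl)lithium | [Li]c1ccc(OCC=C(C)C)c(OC)c1 | intermediate
7 | 3-methoxy-4-prenyloxybenzaldehyde | COc1cc(C=O)ccc1OCC=C(C)C | intermediate
8 | (4-bromo-2-methoxyphenoxy)(tert-butyl)dimethylsilane | COc1cc(Br)ccc1O[Si](C)(C)C(C)(C)C | intermediate
9 | methyl 2-(bromomethyl)prop-2-enoate | COC(=O)C(=C)CBr | starting material
10 | (2R,5R)-1-[2-(methoxycarbonyl)prop-2-en-1-yl]-2,5-dimethylthiolan-1-ium bromide | C[C@@H]1CC[C@@H](C)[S+]1CC(=C)C(=O)OC.[Br-] | intermediate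
11 | methyl 2-[(2S,3S)-3-(3-methoxy-4-prenyloxyphenyl)oxiran-2-yl]prop-2-enoate | COC(=O)C(=C)[C@@H]1O[C@H]1c1ccc(OCC=C(C)C)c(OC)c1 | intermediate
12 | methyl (5R)-5-(3-methoxy-4-prenyloxyphenyl)-2,5-dihydrofuran-3-carboxylate | COC(=O)C1=C[C@@H](OC1)c1ccc(OCC=C(C)C)c(OC)c1 | intermediate
13 | {[(4R,5R)-4-{[dimethyl(propan-2-yloxy)silyl]methyl}-5-(3-methoxy-4-prenyloxyphenyl)oxolan-3-ylidene](methoxy)methoxy}trimethylsilane (alkene geometry not defined) | COC(O[Si](C)(C)C)=C1CO[C@@H](c2ccc(OCC=C(C)C)c(OC)c2)[C@@H]1C[Si](C)(C)OC(C)C | intermediate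
14 | methyl (4R,5R)-4-{[dimethyl(propan-2-yloxy)silyl]methyl}-5-(3-methoxy-4-prenyloxyphenyl)oxolane-3-carboxylate (C3 epimer mixture) | COC(=O)C1CO[C@@H](c2ccc(OCC=C(C)C)c(OC)c2)[C@@H]1C[Si](C)(C)OC(C)C | intermediate
15 | methyl (4S,5R)-4-(hydroxymethyl)-5-(3-methoxy-4-prenyloxyphenyl)oxolane-3-carboxylate (C3 epimer mixture) | COC(=O)C1CO[C@@H](c2ccc(OCC=C(C)C)c(OC)c2)[C@@H]1CO | intermediate
16 | (3aS,4R,6aS)-4-(3-methoxy-4-prenyloxyphenyl)tetrahydro-1H,3H-furo[3,4-c]furan-1-one | O=C1OC[C@@H]2[C@H]1CO[C@H]2c1ccc(OCC=C(C)C)c(OC)c1 | intermediate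
17 | [4-(tert-butyldimethylsilyloxy)-3-methoxyphenyl]lithium | [Li]c1ccc(O[Si](C)(C)C(C)(C)C)c(OC)c1 | intermediate
18 | (3aS,4R,6aS)-1-[4-(tert-butyldimethylsilyloxy)-3-methoxyphenyl]-4-(3-methoxy-4-prenyloxyphenyl)tetrahydro-1H,3H-furo[3,4-c]furan-1-ol (anomer mixture at C1) | OC1(c2ccc(O[Si](C)(C)C(C)(C)C)c(OC)c2)OC[C@@H]2[C@H]1CO[C@H]2c1ccc(OCC=C(C)C)c(OC)c1 | intermediate
19 | tert-butyl{2-methoxy-4-[(1S,3aS,4R,6aS)-4-(3-methoxy-4-prenyloxyphenyl)tetrahydro-1H,3H-furo[3,4-c]furan-1-yl]phenoxy}dimethylsilane | COc1cc([C@H]2OC[C@@H]3[C@H]2CO[C@H]3c2ccc(OCC=C(C)C)c(OC)c2)ccc1O[Si](C)(C)C(C)(C)C | intermediate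
20 | 2-methoxy-4-[(1S,3aS,4R,6aS)-4-(3-methoxy-4-prenyloxyphenyl)tetrahydro-1H,3H-furo[3,4-c]furan-1-yl]phenol | COc1cc([C@H]2OC[C@@H]3[C@H]2CO[C@H]3c2ccc(OCC=C(C)C)c(OC)c2)ccc1O | target

## Step count and risks

Total step count: 12. Longest linear sequence: 11 (steps 1–4, then 6–12; step 5 is the side branch).

**Step 6 (asymmetric ylide epoxidation).** The ester-conjugated allyl ylide may give modest enantioselectivity or react with the acrylate units present. Fallback, from 7 back to 11: aldehyde 7 is condensed with pyruvic acid (KOH, MeOH) to (3E)-4-(3-methoxy-4-prenyloxyphenyl)-2-oxobut-3-enoic acid F1. This is esterified (MeI, K2CO3, DMF) to methyl (3E)-4-(3-methoxy-4-prenyloxyphenyl)-2-oxobut-3-enoate F2. The enone is epoxidised enantioselectively (t-BuOOH, La(OiPr)3, BINOL of the enantiomer that gives the required sense, Ph3As=O, THF) to methyl 2-[(2R,3S)-3-(3-methoxy-4-prenyloxyphenyl)oxiran-2-yl]-2-oxoacetate F3. Wittig methylenation of the ketone (Ph3P=CH2, THF, −78 °C) then gives 11.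

**Step 7 (the new ring expansion).** The zwitterion may fail to close, or the oxirane may rearrange. Fallback by known chemistry, from 7 back to 12: aldehyde 7 is vinylated enantioselectively (divinylzinc, 3-exo-(dimethylamino)isoborneol of the enantiomer that gives the R alcohol, toluene) to (1R)-1-(3-methoxy-4-prenyloxyphenyl)prop-2-en-1-ol F4. Its sodium alkoxide is alkylated by 9 (NaH, THF) to methyl 2-({[(1R)-1-(3-methoxy-4-prenyloxyphenyl)prop-2-en-1-yl]oxy}methyl)prop-2-enoate F5. Ring-closing metathesis (second-generation Grubbs catalyst, RuCl2(H2IMes)(PCy3)(=CHPh), CH2Cl2, 40 °C) then gives 12.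

**Step 8 (conjugate addition to a hindered γ-alkoxy enoate).** Ring-opening by elimination or low conversion is possible. Fallback, from 12 back to 16: ester 12 is β-borylated (B2pin2, CuCl, NaOt-Bu, DPEphos, MeOH, THF) to methyl (4R,5R)-5-(3-methoxy-4-prenyloxyphenyl)-4-(4,4,5,5-tetramethyl-1,3,2-dioxaborolan-2-yl)oxolane-3-carboxylate F6. Matteson homologation (BrCH2Cl, n-BuLi, THF, −78 °C) gives methyl (4R,5R)-5-(3-methoxy-4-prenyloxyphenyl)-4-[(4,4,5,5-tetramethyl-1,3,2-dioxaborolan-2-yl)methyl]oxolane-3-carboxylate F7. Oxidation (NaBO3·4H2O, THF/H2O) gives hydroxy ester 15, which DBU in toluene converts into 16.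

Further compounds

F1 | step 6 | (3E)-4-(3-methoxy-4-prenyloxyphenyl)-2-oxobut-3-enoic acid | COc1cc(/C=C/C(=O)C(O)=O)ccc1OCC=C(C)C
F2 | step 6 | methyl (3E)-4-(3-methoxy-4-prenyloxyphenyl)-2-oxobut-3-enoate | COC(=O)C(=O)/C=C/c1ccc(OCC=C(C)C)c(OC)c1
F3 | step 6 | methyl 2-[(2R,3S)-3-(3-methoxy-4-prenyloxyphenyl)oxiran-2-yl]-2-oxoacetate | COC(=O)C(=O)[C@@H]1O[C@H]1c1ccc(OCC=C(C)C)c(OC)c1
F4 | step 7 | (1R)-1-(3-methoxy-4-prenyloxyphenyl)prop-2-en-1-ol | C=C[C@@H](O)c1ccc(OCC=C(C)C)c(OC)c1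
F5 | step 7 | methyl 2-({[(1R)-1-(3-methoxy-4-prenyloxyphenyl)prop-2-en-1-yl]oxy}methyl)prop-2-enoate | C=C[C@@H](OCC(=C)C(=O)OC)c1ccc(OCC=C(C)C)c(OC)c1
F6 | step 8 | methyl (4R,5R)-5-(3-methoxy-4-prenyloxyphenyl)-4-(4,4,5,5-tetramethyl-1,3,2-dioxaborolan-2-yl)oxolane-3-carboxylate (C3 epimer mixture) | COC(=O)C1CO[C@@H](c2ccc(OCC=C(C)C)c(OC)c2)[C@@H]1B1OC(C)(C)C(C)(C)O1
F7 | step 8 | methyl (4R,5R)-5-(3-methoxy-4-prenyloxyphenyl)-4-[(4,4,5,5-tetramethyl-1,3,2-dioxaborolan-2-yl)methyl]oxolane-3-carboxylate (C3 epimer mixture) | COC(=O)C1CO[C@@H](c2ccc(OCC=C(C)C)c(OC)c2)[C@@H]1CB1OC(C)(C)C(C)(C)O1
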